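The synthesis rests on cutting the lower chroman at C3–C4 and O1–C2. O1, C8a, C4a and C4 of the lower A ring, with the C7 oxygen para to C4a, are a latent o-quinone methide. C2 and C3 are the carboxyl and α-carbon of an arylacetic acid on the central ring. A carbene-catalysed formal [4+2] annulation joins the finished (3R,4S)-4-arylisoflavan acid to a simple silyloxybenzyl bromide, closes the last ring and sets lower C3 (R) under catalyst control. Earlier, the same carboxyl group is the leaving group of a racemic isochromanone. Its o-quinone methide builds the upper chroman enantioconvergently by enamine catalysis.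

Key step: step 11

Locants: "upper" is the 3,4-diarylchroman unit, "lower" is the 3-arylchroman unit, and "central ring" is the arene that joins them. Chroman numbering (O1, C2, C3, C4, C4a to C8a) is used in both units.
Assumption: the sense of induction in steps 6 and 11 is assigned from the accepted shielding models of the two catalysts; both antipodes of each catalyst are commercial, so a reversed sense would only require the other antipode.

Step 1
Reactants: 1 methyl 2-(3,5-dihydroxyphenyl)acetate
Product: 2 methyl 2-(2-formyl-3,5-dihydroxyphenyl)acetate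
Conditions: POCl3, DMF, MeCN, 0 °C → rt; then H2O, 50 °C
Reagents that add atoms: N,N-dimethylformamide CN(C)C=O; water O
Why: Vilsmeier–Haack formylation of a 5-substituted resorcinol goes, as with orcinol, to the position ortho to the side chain and para to one hydroxyl rather than between the two hydroxyls, which fixes the 1,2,3,5-pattern of the central ring.

Step 2
Reactants: 2 methyl 2-(2-formyl-3,5-dihydroxyphenyl)acetate
Product: 4 methyl 2-[5-(benzyloxy)-2-formyl-3-methoxyphenyl]acetate, via monobenzyl ether 3 (not isolated)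
Conditions: BnBr (1.0 equiv), K2CO3, acetone, rt; then MeI (excess), reflux
Reagents that add atoms: benzyl bromide BrCc1ccccc1; iodomethane CI
Why: Williamson etherification in two stages, in which the 5-OH para to the aldehyde is the more acidic and is not hydrogen-bonded, so it takes the single equivalent of benzyl bromide first (the selectivity known from 2,4-dihydroxybenzaldehyde), and the chelated 3-OH is then methylated at reflux.

Step 3
Reactants: 4 methyl 2-[5-(benzyloxy)-2-formyl-3-methoxyphenyl]acetate; 5 3-(benzyloxy)phenol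
Product: 8 rac-6-(benzyloxy)-1-[4-(benzyloxy)-2-hydroxyphenyl]-8-methoxyisochroman-3-one, via bromomagnesium phenolate 6 (not isolated), via benzhydrol ester 7 (not isolated)
Conditions: 5, EtMgBr (1.0 equiv), Et2O, 0 °C; solvent change to toluene; 4, rt → 45 °C; aq NH4Cl
Reagents that add atoms: none
Why: Ortho-specific hydroxyalkylation of a bromomagnesium phenolate by an aldehyde (six-membered Mg chelate) forms the C–C bond ortho to OH and, for steric reasons, para to OBn, and the magnesium alkoxide then transesterifies onto the neighbouring CH2CO2Me to give the δ-lactone, whose racemic centre is erased in step 6.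

Step 4
Reactants: 9 2-hydroxy-4,5-dimethoxybenzaldehyde
Product: 10 2-(benzyloxy)-4,5-dimethoxybenzaldehyde
Conditions: BnBr, K2CO3, DMF, 50 °C
Reagents that add atoms: benzyl bromide BrCc1ccccc1
Why: Williamson etherification of the only phenol, which masks the later upper 2'-OH with the same group as all other free phenols of the target.

Step 5
Reactants: 10 2-(benzyloxy)-4,5-dimethoxybenzaldehyde
Product: 12 2-[2-(benzyloxy)-4,5-dimethoxyphenyl]acetaldehyde, via enol ether 11 (not isolated)
Conditions: MeOCH2PPh3Cl, KOt-Bu, THF, 0 °C → rt; then 2 M HCl, THF, 40 °C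
Reagents that add atoms: (methoxymethyl)triphenylphosphonium chloride COC[P+](c1ccccc1)(c1ccccc1)c1ccccc1.[Cl-]; water O
Why: Wittig methoxymethylenation followed by acid hydrolysis of the enol ether is the standard one-carbon homologation of an aryl aldehyde to an arylacetaldehyde and creates no stereocentre.

Step 6
Reactants: 8 rac-6-(benzyloxy)-1-[4-(benzyloxy)-2-hydroxyphenyl]-8-methoxyisochroman-3-one; 12 2-[2-(benzyloxy)-4,5-dimethoxyphenyl]acetaldehyde
Product: 14 2-{5-(benzyloxy)-2-[(3R,4S)-7-(benzyloxy)-3-[2-(benzyloxy)-4,5-dimethoxyphenyl]-2-hydroxychroman-4-yl]-3-methoxyphenyl}acetic acid (anomer mixture at C2), via o-quinone methide acid 13 (not isolated)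
Conditions: (R)-α,α-diphenylprolinol trimethylsilyl ether (20 mol %), i-Pr2NEt (20 mol %), CHCl3, 0 °C → rt
Reagents that add atoms: none
Why: Enamine-catalysed formal [4+2] annulation (Michael addition–hemiacetalisation) of an aldehyde with an o-quinone methide made in situ, in which phenol-assisted loss of the lactone carboxylate turns both enantiomers of 8 into the same planar 13, the catalyst-bound E-enamine of 12, shielded on one face by the CPh2OTMS group, adds through the synclinal approach known from nitroalkene additions to give the syn adduct, that is trans-(3R,4S), and the phenol closes the lactol, while residual cis material can drain to trans through the epimerisable C3.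

Step 7
Reactants: 14 lactol acid from step 6
Product: 15 2-{5-(benzyloxy)-2-[(3R,4S)-7-(benzyloxy)-3-[2-(benzyloxy)-4,5-dimethoxyphenyl]chroman-4-yl]-3-methoxyphenyl}acetic acid
Conditions: Et3SiH, BF3·OEt2, CH2Cl2, −78 → −20 °C
Reagents that add atoms: none
Why: Ionic hydrogenation of the lactol (BF3 gives the C2 oxocarbenium ion, Et3SiH delivers hydride) leaves the carboxylic acid and the benzyl ethers alone, does not touch C4, and keeps C3 in its favoured trans arrangement.

Step 8
Reactants: 16 4-(benzyloxy)-2-hydroxybenzaldehyde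
Product: 17 4-(benzyloxy)-2-[(tert-butyldimethylsilyl)oxy]benzaldehyde
Conditions: TBSCl, imidazole, DMF, rt
Reagents that add atoms: tert-butyldimethylsilyl chloride CC(C)(C)[Si](C)(C)Cl
Why: Imidazole-promoted silylation of the phenol masks the future O1 until fluoride is added in step 11.

Step 9
Reactants: 17 4-(benzyloxy)-2-[(tert-butyldimethylsilyl)oxy]benzaldehyde
Product: 18 {4-(benzyloxy)-2-[(tert-butyldimethylsilyl)oxy]phenyl}methanol
Conditions: NaBH4, MeOH/THF, −10 °C
Reagents that add atoms: none
Why: Borohydride reduction of the aldehyde, in which the protic solvent and low temperature protonate the alkoxide at once and should suppress O-to-O silyl migration.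

Step 10
Reactants: 18 {4-(benzyloxy)-2-[(tert-butyldimethylsilyl)oxy]phenyl}methanol
Product: 19 [5-(benzyloxy)-2-(bromomethyl)phenoxy](tert-butyl)dimethylsilane
Conditions: CBr4, PPh3, CH2Cl2, 0 °C; short silica plug, used at once
Reagents that add atoms: tetrabromomethane BrC(Br)(Br)Br
Why: The Appel bromination runs under neutral conditions that spare the aryl silyl ether, and immediate use allows for the lability of this electron-rich benzylic bromide.

Step 11
Reactants: 15 2-{5-(benzyloxy)-2-[(3R,4S)-7-(benzyloxy)-3-[2-(benzyloxy)-4,5-dimethoxyphenyl]chroman-4-yl]-3-methoxyphenyl}acetic acid; 19 [5-(benzyloxy)-2-(bromomethyl)phenoxy](tert-butyl)dimethylsilane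
Product: 22 (3R)-7-(benzyloxy)-3-{5-(benzyloxy)-2-[(3R,4S)-7-(benzyloxy)-3-[2-(benzyloxy)-4,5-dimethoxyphenyl]chroman-4-yl]-3-methoxyphenyl}chroman-2-one, via acyl imidazole 20 (not isolated), via o-quinone methide 21 (not isolated)
Conditions: CDI (1.1 equiv), THF, rt, 1 h; then (5aR,10bS)-N-mesityl aminoindanol-derived triazolium BF4 (20 mol %), i-Pr2NEt (30 mol %), CsF, 18-crown-6, 4 Å MS, 19 added over 6 h, THF, −20 °C
Reagents that add atoms: none
Why: CDI turns the acid into 20, the carbene displaces imidazole and the catalyst-bound acyl azolium is deprotonated to its Z-enolate, while fluoride strips the silyl group of 19 so that the phenoxide expels bromide and the A ring is dearomatised to 21; the enolate α-carbon then adds to the exocyclic CH2 (C3–C4 bond, driven by rearomatisation) and the freed phenoxide O1 is acylated by the acyl azolium (O1–C2 bond), which releases the carbene. The closest known reaction type is the carbene-catalysed formal [4+2] annulation (dual Lewis-base activation) of acyl imidazoles or in situ activated carboxylic acids with fluoride-generated o-quinone methides to 3-substituted dihydrocoumarins, which can also be described as an inverse-electron-demand oxa-Diels–Alder reaction. The only ring closed is the six-membered pyranone, by intermolecular conjugate addition followed by 6-exo-trig lactonisation. The single new stereocentre, lower C3, is set by the catalyst: the indane wall covers the Si face of the α-carbon, so the CH2 of 21 arrives on the Re face (C2 > aryl > H) and gives R, while the upper C3 and C4 centres on the ortho substituent act only as a matched or mismatched perturbation. The step needs capture of 21 before it oligomerises, which slow release by sparingly soluble CsF, slow addition of 19 and the unhindered CH2 terminus that tolerates the crowded enolate should secure, and it needs the acidic C3–H of 22 to stay in place, which low temperature, the weak bases present and the twisted, poorly conjugating ortho-substituted aryl group should secure. All phenols of 15 are benzyl ethers, so O1 is the only oxygen nucleophile able to turn the catalyst over.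

Step 12
Reactants: 22 lactone from step 11
Product: 24 (3R)-7-(benzyloxy)-3-{5-(benzyloxy)-2-[(3R,4S)-7-(benzyloxy)-3-[2-(benzyloxy)-4,5-dimethoxyphenyl]chroman-4-yl]-3-methoxyphenyl}chroman (tetra-O-benzyl ether of the target), via lactol 23 (not isolated)
Conditions: DIBAL-H (1.1 equiv), CH2Cl2, −78 °C; then Et3SiH, BF3·OEt2, −78 → −30 °C
Reagents that add atoms: none
Why: DIBAL-H reduction of a dihydrocoumarin stops at the aluminium lactolate at −78 °C, and the ionic hydrogenation that follows (C2 oxocarbenium ion, hydride from Et3SiH) removes the temporary C2 oxygen without opening the ring, hydride capture at low temperature being expected to outrun loss of the C3 proton so that C3 stays R.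

Step 13
Reactants: 24 tetra-O-benzyl ether of the target
Product: 25 (3R)-3-{5-hydroxy-2-[(3R,4S)-7-hydroxy-3-(2-hydroxy-4,5-dimethoxyphenyl)chroman-4-yl]-3-methoxyphenyl}chroman-7-ol (CNP0266829.1)
Conditions: H2 (1 atm), 10 % Pd/C, EtOAc/MeOH, rt
Reagents that add atoms: none
Why: Catalytic hydrogenolysis cleaves the four benzyl aryl ethers, while the methyl ethers, the two chroman O1–C2 bonds (C2 is not benzylic) and the three stereocentres are not affected.

Compound list
1 | methyl 2-(3,5-dihydroxyphenyl)acetate | COC(=O)Cc1cc(O)cc(O)c1 | starting material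
2 | methyl 2-(2-formyl-3,5-dihydroxyphenyl)acetate | COC(=O)Cc1cc(O)cc(O)c1C=O | intermediate
3 | methyl 2-[5-(benzyloxy)-2-formyl-3-hydroxyphenyl]acetate | COC(=O)Cc1cc(OCc2ccccc2)cc(O)c1C=O | intermediate
4 | methyl 2-[5-(benzyloxy)-2-formyl-3-methoxyphenyl]acetate | COC(=O)Cc1cc(OCc2ccccc2)cc(OC)c1C=O | intermediate
5 | 3-(benzyloxy)phenol | Oc1cccc(OCc2ccccc2)c1 | starting material
6 | bromomagnesium 3-(benzyloxy)phenolate | Br[Mg]Oc1cccc(OCc2ccccc2)c1 | intermediate
7 | methyl 2-(5-(benzyloxy)-2-{[4-(benzyloxy)-2-hydroxyphenyl](hydroxy)methyl}-3-methoxyphenyl)acetate, racemic | COC(=O)Cc1cc(OCc2ccccc2)cc(OC)c1C(O)c1ccc(OCc2ccccc2)cc1O | intermediate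
8 | rac-6-(benzyloxy)-1-[4-(benzyloxy)-2-hydroxyphenyl]-8-methoxyisochroman-3-one | COc1cc(OCc2ccccc2)cc2CC(=O)OC(c3ccc(OCc4ccccc4)cc3O)c12 | intermediate
9 | 2-hydroxy-4,5-dimethoxybenzaldehyde | COc1cc(O)c(C=O)cc1OC | starting material
10 | 2-(benzyloxy)-4,5-dimethoxybenzaldehyde | COc1cc(OCc2ccccc2)c(C=O)cc1OC | intermediate
11 | 1-(benzyloxy)-4,5-dimethoxy-2-(2-methoxyvinyl)benzene, E/Z mixture | COC=Cc1cc(OC)c(OC)cc1OCc1ccccc1 | intermediate
12 | 2-[2-(benzyloxy)-4,5-dimethoxyphenyl]acetaldehyde | O=CCc1cc(OC)c(OC)cc1OCc1ccccc1 | intermediate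
13 | 2-(5-(benzyloxy)-2-{[4-(benzyloxy)-6-oxocyclohexa-2,4-dien-1-ylidene]methyl}-3-methoxyphenyl)acetic acid | O=C1C=C(OCc2ccccc2)C=CC1=Cc1c(OC)cc(OCc2ccccc2)cc1CC(=O)O | intermediate
14 | 2-{5-(benzyloxy)-2-[(3R,4S)-7-(benzyloxy)-3-[2-(benzyloxy)-4,5-dimethoxyphenyl]-2-hydroxychroman-4-yl]-3-methoxyphenyl}acetic acid, anomer mixture | COc1cc(OCc2ccccc2)c([C@@H]2C(O)Oc3cc(OCc4ccccc4)ccc3[C@H]2c2c(OC)cc(OCc3ccccc3)cc2CC(=O)O)cc1OC | intermediate
15 | 2-{5-(benzyloxy)-2-[(3R,4S)-7-(benzyloxy)-3-[2-(benzyloxy)-4,5-dimethoxyphenyl]chroman-4-yl]-3-methoxyphenyl}acetic acid | COc1cc(OCc2ccccc2)c([C@@H]2COc3cc(OCc4ccccc4)ccc3[C@H]2c2c(OC)cc(OCc3ccccc3)cc2CC(=O)O)cc1OC | intermediate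
16 | 4-(benzyloxy)-2-hydroxybenzaldehyde | O=Cc1ccc(OCc2ccccc2)cc1O | starting material
17 | 4-(benzyloxy)-2-[(tert-butyldimethylsilyl)oxy]benzaldehyde | O=Cc1ccc(OCc2ccccc2)cc1O[Si](C)(C)C(C)(C)C | intermediate
18 | {4-(benzyloxy)-2-[(tert-butyldimethylsilyl)oxy]phenyl}methanol | OCc1ccc(OCc2ccccc2)cc1O[Si](C)(C)C(C)(C)C | intermediate
19 | [5-(benzyloxy)-2-(bromomethyl)phenoxy](tert-butyl)dimethylsilane | BrCc1ccc(OCc2ccccc2)cc1O[Si](C)(C)C(C)(C)C | intermediate
20 | acyl imidazole of 15 | COc1cc(OCc2ccccc2)c([C@@H]2COc3cc(OCc4ccccc4)ccc3[C@H]2c2c(OC)cc(OCc3ccccc3)cc2CC(=O)n2ccnc2)cc1OC | intermediate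
21 | 3-(benzyloxy)-6-methylidenecyclohexa-2,4-dien-1-one | C=C1C=CC(OCc2ccccc2)=CC1=O | intermediate
22 | (3R)-7-(benzyloxy)-3-{5-(benzyloxy)-2-[(3R,4S)-7-(benzyloxy)-3-[2-(benzyloxy)-4,5-dimethoxyphenyl]chroman-4-yl]-3-methoxyphenyl}chroman-2-one | COc1cc(OCc2ccccc2)c([C@@H]2COc3cc(OCc4ccccc4)ccc3[C@H]2c2c(OC)cc(OCc3ccccc3)cc2[C@@H]2C(=O)Oc3cc(OCc4ccccc4)ccc3C2)cc1OC | intermediate
23 | chroman-2-ol (lactol) of 22, anomer mixture | COc1cc(OCc2ccccc2)c([C@@H]2COc3cc(OCc4ccccc4)ccc3[C@H]2c2c(OC)cc(OCc3ccccc3)cc2[C@@H]2C(O)Oc3cc(OCc4ccccc4)ccc3C2)cc1OC | intermediate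
24 | tetra-O-benzyl ether of the target, upper (3R,4S), lower (3R) | COc1cc(OCc2ccccc2)c([C@@H]2COc3cc(OCc4ccccc4)ccc3[C@H]2c2c(OC)cc(OCc3ccccc3)cc2[C@@H]2COc3cc(OCc4ccccc4)ccc3C2)cc1OC | intermediate
25 | (3R)-3-{5-hydroxy-2-[(3R,4S)-7-hydroxy-3-(2-hydroxy-4,5-dimethoxyphenyl)chroman-4-yl]-3-methoxyphenyl}chroman-7-ol | COc1cc(O)c([C@@H]2COc3cc(O)ccc3[C@H]2c2c(OC)cc(O)cc2[C@@H]2COc3cc(O)ccc3C2)cc1OC | target

Total step count: 13. Longest linear sequence: 8 steps (1, 2, 3, 6, 7, 11, 12, 13).

Steps most likely to fail

Step 11. The transient o-quinone methide may oligomerise or be taken by imidazole faster than the crowded enolate captures it. Fluoride may also epimerise the acidic C3–H of the product. The fallback replaces catalysis by auxiliary control. It sets out from 15 and 19 and returns at 22. Compound 15 is activated with pivaloyl chloride/Et3N and coupled with lithiated (R)-4-benzyl-1,3-oxazolidin-2-one to the N-acyl oxazolidinone F1. Its sodium Z-enolate (NaHMDS, THF, −78 °C) is alkylated with 19 on the face away from the benzyl group (Evans alkylation) to the (R)-configured silyl ether imide F2. TBAF buffered with AcOH then frees the phenol, which attacks the exocyclic imide carbonyl (6-exo-trig), expels the auxiliary and gives 22. The pyran ring is still the last ring closed.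

Step 6. Bond formation between the two hindered carbons may be slow, so that self-condensation of the arylacetaldehyde competes. A kinetic cis adduct that epimerises at C3 ends in the enantiomeric trans series, which erodes the enantiomeric purity. The fallback replaces asymmetric catalysis by classical resolution through the carboxylic acid. It sets out from 8 and 12 and returns at 15. The annulation is run with achiral pyrrolidine/AcOH at 40 °C to the racemic trans lactol acid F3. Ionic hydrogenation as in step 7 gives the racemic trans acid F4. Fractional crystallisation with 1-phenylethylamine of the appropriate hand should give the diastereomerically pure ammonium salt F5, from which dilute HCl releases 15. One trial crystallisation settles which enantiomer of the amine makes the salt of 15 the less soluble.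

Step 3. The electron-rich, di-ortho-substituted aldehyde may react sluggishly with the magnesium phenolate. The product may also ionise under the reaction conditions and arylate a second phenolate. The fallback is a boron-templated condensation. It sets out from 4 and 5 and returns at 8. Compounds 4 and 5 are heated with phenylboronic acid and catalytic propionic acid in refluxing toluene (Dean–Stark) to give the 2-phenyl-4H-1,3,2-benzodioxaborin F6. In it, boron ties the phenol oxygen to the aldehyde, delivers the carbon ortho to oxygen and masks the benzhydrol against over-reaction. Exchange with propane-1,3-diol releases 7, which lactonises to 8.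

Further compounds
F1 | step 11 | (R)-4-benzyl-3-(arylacetyl)-1,3-oxazolidin-2-one derived from 15 | COc1cc(OCc2ccccc2)c([C@@H]2COc3cc(OCc4ccccc4)ccc3[C@H]2c2c(OC)cc(OCc3ccccc3)cc2CC(=O)N2[C@H](Cc3ccccc3)COC2=O)cc1OC
F2 | step 11 | α-(R)-alkylated imide that carries the 4-(benzyloxy)-2-(TBSO)benzyl group | COc1cc(OCc2ccccc2)c([C@@H]2COc3cc(OCc4ccccc4)ccc3[C@H]2c2c(OC)cc(OCc3ccccc3)cc2[C@@H](Cc2ccc(OCc3ccccc3)cc2O[Si](C)(C)C(C)(C)C)C(=O)N2[C@H](Cc3ccccc3)COC2=O)cc1OC
F3 | step 6 | racemic trans lactol acid (both enantiomers) | COc1cc(OCc2ccccc2)c([C@@H]2C(O)Oc3cc(OCc4ccccc4)ccc3[C@H]2c2c(OC)cc(OCc3ccccc3)cc2CC(=O)O)cc1OC.COc1cc(OCc2ccccc2)c([C@H]2C(O)Oc3cc(OCc4ccccc4)ccc3[C@@H]2c2c(OC)cc(OCc3ccccc3)cc2CC(=O)O)cc1OC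
F4 | step 6 | racemic trans acid (both enantiomers) | COc1cc(OCc2ccccc2)c([C@@H]2COc3cc(OCc4ccccc4)ccc3[C@H]2c2c(OC)cc(OCc3ccccc3)cc2CC(=O)O)cc1OC.COc1cc(OCc2ccccc2)c([C@H]2COc3cc(OCc4ccccc4)ccc3[C@@H]2c2c(OC)cc(OCc3ccccc3)cc2CC(=O)O)cc1OC
F5 | step 6 | 1-phenylethylammonium salt of 15 (one enantiomer of the amine, whose configuration the SMILES omits) | COc1cc(OCc2ccccc2)c([C@@H]2COc3cc(OCc4ccccc4)ccc3[C@H]2c2c(OC)cc(OCc3ccccc3)cc2CC(=O)[O-])cc1OC.CC([NH3+])c1ccccc1
F6 | step 3 | methyl 2-{5-(benzyloxy)-2-[7-(benzyloxy)-2-phenyl-4H-1,3,2-benzodioxaborin-4-yl]-3-methoxyphenyl}acetate, racemic | COC(=O)Cc1cc(OCc2ccccc2)cc(OC)c1C1OB(c2ccccc2)Oc2cc(OCc3ccccc3)ccc12
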